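Atom labels C1–C15 follow the germacrane numbering of the target in every intermediate, including open-chain ones.

## The problem

The target 36 is a ten-membered carbocycle (C1–C10) fused at C6–C7 to a butenolide (C12, O, C6, C7=C11). Its α-carbon C11 bears the acetoxymethyl group C13, trans-oxiranes span C1–C10 and C4–C5, and the C8 oxygen carries (R)-3-chloro-2-hydroxy-2-methylpropanoate. Seven stereocentres must be set. C4, C8 and C2′ of the side chain are isolated from one another and need the chiral pool or reagent control. C5 and C6 adjoin C4 and can be induced from it, and C1/C10 follow from an E-alkene and the facial bias of the finished ring. Closing the ten-membered ring is the central difficulty, because entropy and transannular strain favour oligomers. The late intermediates tolerate neither strong acid nor strong base. Acid opens the oxiranes, transannularly once both are present. Base removes the butenolide γ-hydrogen at C6, which epimerises C6 or expels the C5 oxygen, and it also closes the chlorohydrin ester to a glycidate and cleaves the allylic acetate. The enabling feature is that C6 is the γ-carbon of the butenolide, the nucleophilic end of a 2-silyloxyfuran, and C5 is an oxirane carbon attached to the tertiary, methyl-bearing C4–O. C4 with its methyl group, its oxygen and the chain C3–C2–C1=C10 is the carbon pattern and configuration of (R)-linalool, so C5 can be an aldehyde on a linalool-derived centre and the C5–C6 bond can close the ring.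

## Retrosynthesis

**C1–O and C10–O.** The 1,10-oxirane of 36 is removed last, giving the 1(10)E-alkene 35. The alkene geometry is already fixed, and a peracid reaches only the outer face of a trans-cyclodecene, so one reagent should set both centres. Installing this oxirane earlier would expose it to the Lewis acid of the ring closure. The forward reaction must spare the electron-poor C7=C11 bond and the 4,5-oxirane.

**C8 ester and C13 acetate.** Cutting the C8–O acyl bond of 35 gives the alcohol 30 and the acid 31, which is used as bought. Cutting the acetate of 30 gives the diol 29. Both base-labile esters therefore enter after the last fluoride treatment. The forward steps need a primary-over-secondary acetylation and an acylation with an α-hydroxy acid whose hydroxyl is masked only in the flask.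

**C4–O–C5 oxirane.** The oxirane of 29 is cut at the C5–O bond, leaving the oxygen on C4, where linalool provides it. This leads to the mesylate 26 and the alcohol 25. Epoxidising a 4,5-alkene would be the usual cut, but no step of this plan delivers that alkene, whereas the aldol delivers a C5 carbinol next to the C4 oxygen. The price is that C5 must be formed with the configuration opposite to that of the target, because the closure inverts it.

**C5–C6 (key).** Cutting C5–C6 of 25 opens the ten-membered ring to the silyloxyfuran aldehyde 24. No neighbouring cut does as much: the C8–C9 cut makes no stereocentre, and a cut at C1=C10 would leave the alkene geometry to an olefination in a medium ring. This cut forms the ring, the lactone fusion centre C6 and the carbinol C5 next to the existing centre C4. The forward reaction must favour one of four diastereomers. To that end the C8 and C13 oxygens of 24 are tied in a di-tert-butylsilylene, which lets C8 decide the face of the furan that the tether can reach.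

**Silyloxyfuran, aldehyde and butenolide.** 24 is the silyl dienol ether of the butenolide 23. The aldehyde of 23 comes from the 4,5-acetonide 20 through 21 and 22, so the α-silyloxy aldehyde exists only for two steps. The butenolide carbonyl of 20 is traced to the C12 bromide of the furan 18. This fixes which α-carbon of a 3,4-disubstituted furan becomes C12, a question that direct oxidation of the furan would leave to small steric differences.

**C8 stereocentre.** The silylene 18 comes from the diol 17 and the alcohol 16, and the carbinol of 16 from the ketone 15. A heteroaryl alkyl ketone is a good substrate for oxazaborolidine-catalysed reduction, so C8 is set by the catalyst, independently of C4.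

**C8–C9.** The ketone 15 is cut between C8 and C9 into the dithiane 12 (an acyl anion at C8) and the allylic bromide 7, by way of 14. The bromide is primary, so a soft carbanion attacks it at C9 without allylic transposition, which an allyl metal adding to an aldehyde would not do.

**Fragments.** The dithiane 12 comes in four steps from the symmetrical furan diol 8, through 9, 10 and 11. Bromination is directed to C12 by the formyl group of 10. The bromide 7 comes from (R)-linalool 1. Exhaustive ozonolysis gives the triol 2 and removes any need to tell the two alkenes apart. The acetonide 3 masks C4–O and C5–O together, and a Wittig reaction (5), reduction (6) and bromination rebuild the E-C1=C10 alkene.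

## Roads not taken

**Alternative 1:** The cut removes both C8–O and C13–O and traces the two oxygens to one molecule of O2. In the forward step, singlet oxygen would add across C8 and C13 of the s-cis diene in 1β,10α:4α,5β-diepoxygermacra-7,11(13)-dien-12,6α-olide A2. This would give the 1,2-dioxine A1, with the alkene moved to C7=C11 and C8 set by the face of attack. Reduction of the O–O bond would then give the 1,10-epoxide of diol 29, which needs only the two acylations.
- Merits: the ring, both oxiranes and C4, C5 and C6 would come from a natural 4,5-epoxygermacranolide, and no macrocyclisation is needed.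
- Weak points: A2 requires a C7–C8 dehydrogenation of an α-methylene lactone for which no reliable method exists. The diene is cross-conjugated with the lactone carbonyl and electron-poor, so cycloaddition should be slow and ene reactions compete. C8 rests on facial selection alone. The peroxide must be reduced beside two oxiranes.
- Comparison: this road is clearly shorter and certain about the ring and C4–C6. The chosen plan offers reagent control at C8, no step without a workable method for making its substrate, and freedom from the supply and absolute configuration of a natural product.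

**Alternative 2:** The cut is the C6–O lactone bond together with the C6–H bond. A cytochrome P450 of the costunolide-synthase type would hydroxylate C6 of the acid A4 on the α face and the alcohol would lactonise to A3. A4 would be made from germacrone A5. Acylation at C8 and a double peracid epoxidation would finish the synthesis.
- Merits: no protecting groups, C6 set by the enzyme, and both oxiranes made from E-alkenes in one operation, as the crossed conformation of germacradienolides allows. The inversion detour at C5 disappears.
- Weak points: the known enzymes accept an 11(13)-ene acid. A4 has a conjugated C7=C11 acid, a doubly allylic C6, an 8-hydroxyl and a 13-acetate, so acceptance is unknown and bench chemistry cannot repair it. A4 itself needs one methyl group of A5 oxidised to the acid, the other to the acetoxymethyl group, and C8 reduced selectively. Germacradienes undergo Cope rearrangement on warming.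
- Comparison: with a suitable enzyme this would be the shortest route. The chosen plan uses reactions of known scope and controls each stereocentre by an identifiable element.

**Alternative 3:** The cut forms C10–C1 and C5–C4 and breaks C5–C10 and C1–C4. Irradiation of the enone A7 with 1-methylcyclobutene A8 would give the tricyclic adduct A9. Heating would open it to the cyclodecadienone A6.
- Merits: the ring is made in two operations without high dilution, both alkene geometries could come from a stereospecific cycloreversion, C8 comes from A7, and both oxiranes could later be made from alkenes.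
- Weak points: regio- and stereochemistry of a photocycloaddition between two trisubstituted alkenes are uncertain. The cycloreversion temperature is close to that of the Cope rearrangement of the 1,5-diene product. C4=C5 emerges as part of an enone, which a peracid does not epoxidise. A6 lacks C11–C13, so the butenolide, the C6 configuration and a C7 alkylation of a macrocyclic enone remain to be solved. A7 needs its own asymmetric synthesis.
- Comparison: ring formation here rests on a known reaction type and is better founded than the key step of the chosen plan. The chosen plan delivers the ring, the lactone fusion and two stereocentres in one step, so far less remains to be done afterwards.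

Key step: step 20

Assumption: commercial (R)-(−)-linalool is taken to be of high enantiomeric purity, since it is the only source of the C4 configuration.

## Route

Step 1
Reactants: 1 (R)-linalool [(3R)-3,7-dimethylocta-1,6-dien-3-ol]
Product: 2 (2R)-2-methylpentane-1,2,5-triol
Conditions: O3, CH2Cl2/MeOH (1:1), −78 °C; then NaBH4, −78 °C → rt
Reagents that add atoms: ozone, [O-][O+]=O
Why: Exhaustive ozonolysis cleaves both alkenes, so no selection between them is needed, and borohydride reduces the peroxidic intermediates and both aldehydes (C1 and C5) to the triol. The C4 carbinol centre is not touched.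

Step 2
Reactants: 2 (2R)-2-methylpentane-1,2,5-triol
Product: 3 3-[(4R)-2,2,4-trimethyl-1,3-dioxolan-4-yl]propan-1-ol
Conditions: 2,2-dimethoxypropane, pyridinium p-toluenesulfonate (cat.), acetone, rt
Reagents that add atoms: 2,2-dimethoxypropane, COC(C)(C)OC
Why: Acetalisation under thermodynamic control favours the five-membered dioxolane on the 1,2-diol (C4–O, C5–O) over seven- or eight-membered acetals, leaving only the C1 hydroxyl free.

Step 3
Reactants: 3 3-[(4R)-2,2,4-trimethyl-1,3-dioxolan-4-yl]propan-1-ol
Product: 5 ethyl (2E)-2-methyl-5-[(4R)-2,2,4-trimethyl-1,3-dioxolan-4-yl]pent-2-enoate, via acetonide aldehyde 4 (not isolated)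
Conditions: 2-iodoxybenzoic acid (IBX), DMSO, rt; then Ph3P=C(CH3)CO2Et, rt
Reagents that add atoms: ethyl 2-(triphenyl-λ5-phosphanylidene)propanoate, CCOC(=O)C(C)=P(c1ccccc1)(c1ccccc1)c1ccccc1
Why: Oxidation to the aldehyde and Wittig olefination in one flask; α-branched stabilised ylides give E-trisubstituted enoates, which sets the E geometry of C1=C10 and adds C9, C10 and C14.

Step 4
Reactants: 5 ethyl (2E)-2-methyl-5-[(4R)-2,2,4-trimethyl-1,3-dioxolan-4-yl]pent-2-enoate
Product: 6 (2E)-2-methyl-5-[(4R)-2,2,4-trimethyl-1,3-dioxolan-4-yl]pent-2-en-1-ol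
Conditions: i-Bu2AlH (2.2 equiv), CH2Cl2, −78 °C; Rochelle salt work-up
Reagents that add atoms: none
Why: 1,2-Reduction of the enoate by the aluminium hydride gives the allylic alcohol; the acetonide and the alkene geometry are unaffected.

Step 5
Reactants: 6 (2E)-2-methyl-5-[(4R)-2,2,4-trimethyl-1,3-dioxolan-4-yl]pent-2-en-1-ol
Product: 7 (4R)-4-[(3E)-5-bromo-4-methylpent-3-en-1-yl]-2,2,4-trimethyl-1,3-dioxolane
Conditions: CBr4, PPh3, 2,6-lutidine (0.2 equiv), CH2Cl2, 0 °C
Reagents that add atoms: tetrabromomethane, BrC(Br)(Br)Br
Why: Appel bromination of a primary allylic alcohol proceeds by SN2 at C9 with retention of the alkene geometry; the buffer protects the acetonide.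

Step 6
Reactants: 8 furan-3,4-diyldimethanol [3,4-bis(hydroxymethyl)furan]
Product: 9 [4-({[tert-butyl(diphenyl)silyl]oxy}methyl)furan-3-yl]methanol
Conditions: t-BuPh2SiCl (1.0 equiv), imidazole, THF, 0 °C; unreacted 8 recovered
Reagents that add atoms: tert-butyl(chloro)diphenylsilane, CC(C)(C)[Si](Cl)(c1ccccc1)c1ccccc1
Why: Monosilylation of a symmetrical diol separates the arm that becomes C13 (silylated) from the arm that becomes C8 (free).

Step 7
Reactants: 9 [4-({[tert-butyl(diphenyl)silyl]oxy}methyl)furan-3-yl]methanol
Product: 10 4-({[tert-butyl(diphenyl)silyl]oxy}methyl)furan-3-carbaldehyde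
Conditions: MnO2 (activated, excess), CH2Cl2, rt
Reagents that add atoms: none
Why: Manganese dioxide oxidises the heteroaryl carbinol to the aldehyde and stops there; the silyl ether prevents lactol and lactone formation.

Step 8
Reactants: 10 4-({[tert-butyl(diphenyl)silyl]oxy}methyl)furan-3-carbaldehyde
Product: 11 5-bromo-4-({[tert-butyl(diphenyl)silyl]oxy}methyl)furan-3-carbaldehyde
Conditions: N-bromosuccinimide, DMF, 0 °C → rt, dark
Reagents that add atoms: N-bromosuccinimide, O=C1CCC(=O)N1Br
Why: Electrophilic aromatic substitution; attack next to the formyl-bearing carbon would place positive charge on that carbon, so bromine enters the α-position beside the silyloxymethyl group. This carbon is the future C12, and the bromine later fixes where the lactone carbonyl forms.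

Step 9
Reactants: 11 5-bromo-4-({[tert-butyl(diphenyl)silyl]oxy}methyl)furan-3-carbaldehyde
Product: 12 {[2-bromo-4-(1,3-dithian-2-yl)furan-3-yl]methoxy}(tert-butyl)diphenylsilane
Conditions: HS(CH2)3SH, BF3·OEt2 (cat.), CH2Cl2, −20 °C
Reagents that add atoms: propane-1,3-dithiol, SCCCS
Why: Lewis-acid-catalysed dithioacetalisation turns the C8 aldehyde into its Corey–Seebach acyl anion precursor; the robust silyl ether and the bromofuran tolerate the catalyst at low temperature.

Step 10
Reactants: 12 {[2-bromo-4-(1,3-dithian-2-yl)furan-3-yl]methoxy}(tert-butyl)diphenylsilane; 7 (4R)-4-[(3E)-5-bromo-4-methylpent-3-en-1-yl]-2,2,4-trimethyl-1,3-dioxolane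
Product: 14 {[2-bromo-4-(2-{(2E)-2-methyl-5-[(4R)-2,2,4-trimethyl-1,3-dioxolan-4-yl]pent-2-en-1-yl}-1,3-dithian-2-yl)furan-3-yl]methoxy}(tert-butyl)diphenylsilane, via lithiodithiane 13 (not isolated)
Conditions: LiN(i-Pr)2 (1.05 equiv), THF, −78 °C; then 7, −78 → −20 °C
Reagents that add atoms: none
Why: Corey–Seebach alkylation forms C8–C9; the amide base removes the sulfur-stabilised, aryl-activated proton without bromine–lithium exchange, and the soft carbanion attacks the primary allylic bromide at C9 by SN2.

Step 11
Reactants: 14 alkylated dithiane (name as under step 10)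
Product: 15 (3E)-1-[5-bromo-4-({[tert-butyl(diphenyl)silyl]oxy}methyl)furan-3-yl]-3-methyl-6-[(4R)-2,2,4-trimethyl-1,3-dioxolan-4-yl]hex-3-en-1-one
Conditions: MeI, CaCO3, MeCN/H2O (4:1), 45 °C
Reagents that add atoms: water, O
Why: Alkylative dithiane hydrolysis (S-methylation, then hydrolysis of the sulfonium salt) under buffered, near-neutral conditions should spare the acetonide and leave the β,γ-alkene out of conjugation.

Step 12
Reactants: 15 (3E)-1-[5-bromo-4-({[tert-butyl(diphenyl)silyl]oxy}methyl)furan-3-yl]-3-methyl-6-[(4R)-2,2,4-trimethyl-1,3-dioxolan-4-yl]hex-3-en-1-one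
Product: 16 (1S,3E)-1-[5-bromo-4-({[tert-butyl(diphenyl)silyl]oxy}methyl)furan-3-yl]-3-methyl-6-[(4R)-2,2,4-trimethyl-1,3-dioxolan-4-yl]hex-3-en-1-ol
Conditions: (R)-1-methyl-3,3-diphenyltetrahydro-1H,3H-pyrrolo[1,2-c][1,3,2]oxazaborole (20 mol%), catecholborane, toluene, −78 °C
Reagents that add atoms: none
Why: Corey–Bakshi–Shibata reduction; the furyl group acts as the large and the allylic methylene as the small substituent, so the R catalyst should deliver hydride to give the 8S carbinol. Catecholborane avoids hydroboration of the alkene.

Step 13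
Reactants: 16 (1S,3E)-1-[5-bromo-4-({[tert-butyl(diphenyl)silyl]oxy}methyl)furan-3-yl]-3-methyl-6-[(4R)-2,2,4-trimethyl-1,3-dioxolan-4-yl]hex-3-en-1-ol
Product: 17 (1S,3E)-1-[5-bromo-4-(hydroxymethyl)furan-3-yl]-3-methyl-6-[(4R)-2,2,4-trimethyl-1,3-dioxolan-4-yl]hex-3-en-1-ol
Conditions: Bu4NF, THF, 0 °C → rt
Reagents that add atoms: none
Why: Fluoride cleaves the silyl ether and frees the C13 hydroxyl beside the C8 hydroxyl; the acetonide, bromofuran and alkene are inert.

Step 14
Reactants: 17 (1S,3E)-1-[5-bromo-4-(hydroxymethyl)furan-3-yl]-3-methyl-6-[(4R)-2,2,4-trimethyl-1,3-dioxolan-4-yl]hex-3-en-1-ol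
Product: 18 cyclic di-tert-butylsilylene of 17 (silicon bridges O8 and O13 in a seven-membered 1,3,2-dioxasilepine fused to the 2-bromofuran; C8 S, acetonide carbon C4 R, 1(10)E)
Conditions: t-Bu2Si(OTf)2, 2,6-lutidine, CH2Cl2, 0 °C
Reagents that add atoms: di-tert-butylsilyl bis(trifluoromethanesulfonate), CC(C)(C)[Si](OS(=O)(=O)C(F)(F)F)(OS(=O)(=O)C(F)(F)F)C(C)(C)C
Why: The two hydroxyls sit on adjacent furan carbons like those of a cis-but-2-ene-1,4-diol, for which seven-membered silylenes form readily. The ring protects both oxygens and fixes the rotamer about C7–C8 for the key step.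

Step 15
Reactants: 18 cyclic di-tert-butylsilylene bromofuran
Product: 20 3,4-disubstituted furan-2(5H)-one corresponding to 18 (C12 carbonyl, C6 methylene, O8/O13 silylene and 4,5-acetonide retained; C8 S, C4 R, 1(10)E), via lithium borate 19 (not isolated)
Conditions: B(Oi-Pr)3, n-BuLi, THF/toluene, −78 °C (in situ quench); then 30% H2O2, aq. NaHCO3, 0 °C; then Et3N (cat.), rt
Reagents that add atoms: hydrogen peroxide, OO
Why: Bromine–lithium exchange with immediate trapping by the borate, then oxidative 1,2-migration from boron to oxygen, gives the 2-hydroxyfuran, which tautomerises to the conjugated butenolide. The carbonyl appears at the carbon brominated in step 8.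

Step 16
Reactants: 20 butenolide acetonide
Product: 21 4,5-diol of 20 (tertiary C4–OH R, primary C5–OH; butenolide and silylene retained)
Conditions: pyridinium p-toluenesulfonate (cat.), MeOH, 0 °C → rt
Reagents that add atoms: none
Why: Mild transketalisation removes the isopropylidene group of the terminal diol; the hindered di-tert-butylsilylene should survive these conditions.

Step 17
Reactants: 21 4,5-diol
Product: 22 4,5-bis(triethylsilyl) ether of 21
Conditions: Et3SiOTf (2.5 equiv), 2,6-lutidine, CH2Cl2, −78 → −40 °C
Reagents that add atoms: triethylsilyl trifluoromethanesulfonate, CC[Si](CC)(CC)OS(=O)(=O)C(F)(F)F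
Why: The silyl triflate silylates the primary and the tertiary hydroxyl; the weak base and low temperature should leave the butenolide un-enolised.

Step 18
Reactants: 22 4,5-bis(triethylsilyl) ether
Product: 23 (4R,8S,1(10)E)-C5 aldehyde bearing the 4-triethylsilyloxy group, the butenolide and the O8/O13 silylene
Conditions: (COCl)2, DMSO, CH2Cl2, −78 → −40 °C; then Et3N, −78 → 0 °C
Reagents that add atoms: none
Why: Under Swern conditions a primary triethylsilyl ether is oxidised directly to the aldehyde while tertiary and cyclic silyl ethers remain, so the α-silyloxy aldehyde forms without a free α-hydroxy aldehyde; C4 is quaternary and cannot epimerise.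

Step 19
Reactants: 23 C5 aldehyde
Product: 24 2-(triisopropylsilyloxy)furan of 23 (furan C12–OSi, C11 with the silylene-bound C13, C7 with C8, C6–H; 4-triethylsilyloxy C5 aldehyde; C4 R, C8 S, 1(10)E)
Conditions: i-Pr3SiOTf (1.2 equiv), Et3N (2 equiv), CH2Cl2, 0 °C; basic aqueous work-up, used without chromatography
Reagents that add atoms: triisopropylsilyl trifluoromethanesulfonate, CC(C)[Si](C(C)C)(C(C)C)OS(=O)(=O)C(F)(F)F
Why: Soft enolisation of the butenolide at the γ-carbon C6 and O-silylation give the aromatic silyloxyfuran; the aldehyde has no α-hydrogen, and excess amine keeps the silyl triflate from starting the aldol early.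

Step 20
Reactants: 24 2-(triisopropylsilyloxy)furan aldehyde
Product: 25 (4R,5S,6S,8S)-8,13-O,O-(di-tert-butylsilanediyl)-5-hydroxy-4-(triethylsilyloxy)germacra-1(10)E,7(11)-dien-12,6-olide
Conditions: BF3·OEt2 (1.5 equiv), CH2Cl2, −78 °C, 24 added over 10 h (final ca. 1 mM); then aq. NaHCO3
Reagents that add atoms: none
Why: Proposed new method: BF3 binds the non-enolisable C5 aldehyde, the silyloxyfuran attacks through its γ-carbon C6 in an open transition state, and transfer of the triisopropylsilyl group to fluoride returns the butenolide; the closest known reaction types are the intermolecular BF3-promoted vinylogous Mukaiyama aldol of 2-silyloxyfurans with α-alkoxy aldehydes, the intramolecular vinylogous aldol of butenolide aldehydes to five- to seven-membered carbocycles, and macrocyclising Mukaiyama aldol reactions of simple silyl enol ethers. The ten-membered carbocycle closes end to end, 10-exo-trig with respect to the aldehyde and enol-endo with respect to the furan C6=C7 bond; slow addition to about 1 mM disfavours oligomers, and the furan, the E-C1=C10 alkene and the quaternary C4 remove rotors from the six-atom tether. C5 is controlled by C4: the triethylsilyloxy group, bulky and not chelated by BF3, stands anti to the incoming carbon, C3 lies beside the carbonyl oxygen and the methyl group on the attack trajectory (polar Felkin–Anh), which for 4R gives the 5S alcohol that the later inversion needs. C6 is controlled by C8 through the silylene: the seven-membered ring keeps the C8 oxygen on the C13 side of the furan, so the benzylic C8–H lies in the furan plane towards C6–H and C9 leaves on one face only, the face from which closure gives 6S. Without the silylene, allylic strain would turn C8–H towards C13 and present the tether on the other face. The step needs the 5S,6S (5,6-erythro) isomer out of four, whereas untethered BF3 additions of silyloxyfurans lean towards threo; that both local preferences fit one unstrained transition state is an assumption. Because C6–H of the product remains acidic, a C6 epimer could in principle be equilibrated, which is a reserve and not part of the plan.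

Step 21
Reactants: 25 macrocyclic hydroxy lactone
Product: 26 5-O-methanesulfonate of 25 (4R,5S,6S,8S)
Conditions: MeSO2Cl, Et3N, CH2Cl2, −20 → 0 °C
Reagents that add atoms: methanesulfonyl chloride, CS(=O)(=O)Cl
Why: Sulfonylation through the small sulfene electrophile reaches the hindered secondary C5 hydroxyl, the only free hydroxyl; short exposure to the amine at low temperature should leave C6–H alone.

Step 22
Reactants: 26 C5 mesylate
Product: 29 (4R,5R,6S,8S)-4,5-epoxy-8,13-dihydroxygermacra-1(10)E,7(11)-dien-12,6-olide, via hydroxy mesylate 27 (not isolated), via silylene epoxide 28 (not isolated)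
Conditions: Bu4NF (4 equiv), THF, 0 °C
Reagents that add atoms: none
Why: Fluoride cleaves the tertiary triethylsilyl ether, and the C4 alkoxide displaces the neighbouring mesylate in a 3-exo-tet Williamson closure with inversion at C5, which gives the trans-oxirane with the linalool oxygen; the same reagent then removes the silylene. The intramolecular displacement should be faster than deprotonation at C6.

Step 23
Reactants: 29 epoxy diol
Product: 30 (4R,5R,6S,8S)-13-acetoxy-4,5-epoxy-8-hydroxygermacra-1(10)E,7(11)-dien-12,6-olide
Conditions: AcCl (1.05 equiv), 2,4,6-collidine, CH2Cl2, −78 °C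
Reagents that add atoms: acetyl chloride, CC(=O)Cl
Why: Kinetic acylation distinguishes the primary allylic C13 hydroxyl from the hindered secondary C8 hydroxyl; the weak, hindered base spares the oxirane and C6–H.

Step 24
Reactants: 30 13-acetate with free C8 hydroxyl; 31 (2R)-3-chloro-2-hydroxy-2-methylpropanoic acid
Product: 35 (4R,5R,6S,8S)-13-acetoxy-8-[(2R)-3-chloro-2-hydroxy-2-methylpropanoyloxy]-4,5-epoxygermacra-1(10)E,7(11)-dien-12,6-olide, via bis-silyl derivative 32 (not isolated), via acid chloride 33 (not isolated), via silyl ether ester 34 (not isolated)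
Conditions: 31, Me3SiCl, pyridine, CH2Cl2, 0 °C; (COCl)2, N,N-dimethylformamide (cat.), 0 °C; then 30, pyridine, 4-(dimethylamino)pyridine (cat.), 0 °C → rt; then citric acid, MeOH, 0 °C
Reagents that add atoms: none
Why: Bis-silylation masks the tertiary hydroxyl, and oxalyl chloride converts the silyl ester into the acid chloride, which has no α-hydrogen and cannot racemise. After acylation of the C8 hydroxyl, mild acidic methanolysis removes the labile tertiary trimethylsilyl ether without base, so the chlorohydrin and the oxirane should survive.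

Step 25
Reactants: 35 1(10)-ene diester
Product: 36 target, (1R,4R,5R,6S,8S,10R)-13-acetoxy-8-[(2R)-3-chloro-2-hydroxy-2-methylpropanoyloxy]-1,10:4,5-diepoxygermacr-7(11)-en-12,6-olide
Conditions: 3-chloroperoxybenzoic acid, NaHCO3, CH2Cl2, 0 °C
Reagents that add atoms: 3-chloroperoxybenzoic acid, OOC(=O)c1cccc(Cl)c1
Why: Prilezhaev epoxidation is stereospecific (E-alkene to trans-oxirane) and chemoselective for the electron-rich C1=C10 bond over the butenolide alkene. C1 and C10 are set by attack on the exposed outer face of the alkene in the crossed germacranolide conformation, which in related 4,5-epoxygermacranolides leads to the 1β,10α-oxirane.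

## Compound list

1 | (R)-linalool, (3R)-3,7-dimethylocta-1,6-dien-3-ol | CC(C)=CCC[C@@](C)(O)C=C | starting material
2 | (2R)-2-methylpentane-1,2,5-triol | OCCC[C@@](C)(O)CO | intermediate
3 | 3-[(4R)-2,2,4-trimethyl-1,3-dioxolan-4-yl]propan-1-ol | OCCC[C@@]1(C)OC(C)(C)OC1 | intermediate
4 | 3-[(4R)-2,2,4-trimethyl-1,3-dioxolan-4-yl]propanal | O=CCC[C@@]1(C)OC(C)(C)OC1 | intermediate (not isolated)
5 | ethyl (2E)-2-methyl-5-[(4R)-2,2,4-trimethyl-1,3-dioxolan-4-yl]pent-2-enoate | CCOC(=O)/C(C)=C/CC[C@@]1(C)OC(C)(C)OC1 | intermediate
6 | (2E)-2-methyl-5-[(4R)-2,2,4-trimethyl-1,3-dioxolan-4-yl]pent-2-en-1-ol | OC/C(C)=C/CC[C@@]1(C)OC(C)(C)OC1 | intermediate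
7 | (4R)-4-[(3E)-5-bromo-4-methylpent-3-en-1-yl]-2,2,4-trimethyl-1,3-dioxolane | BrC/C(C)=C/CC[C@@]1(C)OC(C)(C)OC1 | intermediate
8 | furan-3,4-diyldimethanol | OCc1cocc1CO | starting material
9 | [4-({[tert-butyl(diphenyl)silyl]oxy}methyl)furan-3-yl]methanol | OCc1cocc1CO[Si](c1ccccc1)(c1ccccc1)C(C)(C)C | intermediate
10 | 4-({[tert-butyl(diphenyl)silyl]oxy}methyl)furan-3-carbaldehyde | O=Cc1cocc1CO[Si](c1ccccc1)(c1ccccc1)C(C)(C)C | intermediate
11 | 5-bromo-4-({[tert-butyl(diphenyl)silyl]oxy}methyl)furan-3-carbaldehyde | O=Cc1coc(Br)c1CO[Si](c1ccccc1)(c1ccccc1)C(C)(C)C | intermediate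
12 | {[2-bromo-4-(1,3-dithian-2-yl)furan-3-yl]methoxy}(tert-butyl)diphenylsilane | C1CSC(SC1)c1coc(Br)c1CO[Si](c1ccccc1)(c1ccccc1)C(C)(C)C | intermediate
13 | 2-lithio derivative of 12 (lithium on C2 of the dithiane) | [Li]C1(SCCCS1)c1coc(Br)c1CO[Si](c1ccccc1)(c1ccccc1)C(C)(C)C | intermediate (not isolated)
14 | {[2-bromo-4-(2-{(2E)-2-methyl-5-[(4R)-2,2,4-trimethyl-1,3-dioxolan-4-yl]pent-2-en-1-yl}-1,3-dithian-2-yl)furan-3-yl]methoxy}(tert-butyl)diphenylsilane | C1CSC(SC1)(C/C(C)=C/CC[C@@]2(C)OC(C)(C)OC2)c1coc(Br)c1CO[Si](c1ccccc1)(c1ccccc1)C(C)(C)C | intermediate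
15 | (3E)-1-[5-bromo-4-({[tert-butyl(diphenyl)silyl]oxy}methyl)furan-3-yl]-3-methyl-6-[(4R)-2,2,4-trimethyl-1,3-dioxolan-4-yl]hex-3-en-1-one | O=C(C/C(C)=C/CC[C@@]1(C)OC(C)(C)OC1)c1coc(Br)c1CO[Si](c1ccccc1)(c1ccccc1)C(C)(C)C | intermediate
16 | (1S,3E)-1-[5-bromo-4-({[tert-butyl(diphenyl)silyl]oxy}methyl)furan-3-yl]-3-methyl-6-[(4R)-2,2,4-trimethyl-1,3-dioxolan-4-yl]hex-3-en-1-ol | O[C@@H](C/C(C)=C/CC[C@@]1(C)OC(C)(C)OC1)c1coc(Br)c1CO[Si](c1ccccc1)(c1ccccc1)C(C)(C)C | intermediate
17 | (1S,3E)-1-[5-bromo-4-(hydroxymethyl)furan-3-yl]-3-methyl-6-[(4R)-2,2,4-trimethyl-1,3-dioxolan-4-yl]hex-3-en-1-ol | O[C@@H](C/C(C)=C/CC[C@@]1(C)OC(C)(C)OC1)c1coc(Br)c1CO | intermediate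
18 | cyclic di-tert-butylsilylene of 17 (O8–Si–O13 in a seven-membered ring fused to the 2-bromofuran; C8 S, C4 R, 1(10)E) | CC(C)(C)[Si]1(C(C)(C)C)OCc2c(Br)occ2[C@H](C/C(C)=C/CC[C@@]3(C)OC(C)(C)OC3)O1 | intermediate
19 | lithium triisopropoxyborate of 18 (boron in place of bromine at C12) | CC(C)(C)[Si]1(C(C)(C)C)OCc2c([B-](OC(C)C)(OC(C)C)OC(C)C)occ2[C@H](C/C(C)=C/CC[C@@]3(C)OC(C)(C)OC3)O1.[Li+] | intermediate (not isolated)
20 | furan-2(5H)-one from 18 (C12=O, C6H2; O8/O13 silylene; 4,5-acetonide; C8 S, C4 R, 1(10)E) | CC(C)(C)[Si]1(C(C)(C)C)OCC2=C(COC2=O)[C@H](C/C(C)=C/CC[C@@]3(C)OC(C)(C)OC3)O1 | intermediate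
21 | 4,5-diol of 20 (C4 R) | CC(C)(C)[Si]1(C(C)(C)C)OCC2=C(COC2=O)[C@H](C/C(C)=C/CC[C@@](C)(O)CO)O1 | intermediate
22 | 4,5-bis(triethylsilyl) ether of 21 | CC(C)(C)[Si]1(C(C)(C)C)OCC2=C(COC2=O)[C@H](C/C(C)=C/CC[C@@](C)(O[Si](CC)(CC)CC)CO[Si](CC)(CC)CC)O1 | intermediate
23 | (4R,8S,1(10)E)-4-(triethylsilyloxy) C5 aldehyde with butenolide and O8/O13 silylene | CC(C)(C)[Si]1(C(C)(C)C)OCC2=C(COC2=O)[C@H](C/C(C)=C/CC[C@@](C)(O[Si](CC)(CC)CC)C=O)O1 | intermediate
24 | 2-(triisopropylsilyloxy)furan of 23 (precursor of the key step) | CC(C)(C)[Si]1(C(C)(C)C)OCc2c(O[Si](C(C)C)(C(C)C)C(C)C)occ2[C@H](C/C(C)=C/CC[C@@](C)(O[Si](CC)(CC)CC)C=O)O1 | intermediate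
25 | (4R,5S,6S,8S)-8,13-O,O-(di-tert-butylsilanediyl)-5-hydroxy-4-(triethylsilyloxy)germacra-1(10)E,7(11)-dien-12,6-olide | CC(C)(C)[Si]1(C(C)(C)C)OCC2=C3[C@@H](O1)C/C(C)=C/CC[C@@](C)(O[Si](CC)(CC)CC)[C@@H](O)[C@H]3OC2=O | intermediate
26 | 5-O-methanesulfonate of 25 (4R,5S,6S,8S) | CC(C)(C)[Si]1(C(C)(C)C)OCC2=C3[C@@H](O1)C/C(C)=C/CC[C@@](C)(O[Si](CC)(CC)CC)[C@@H](OS(C)(=O)=O)[C@H]3OC2=O | intermediate
27 | 4-hydroxy 5-methanesulfonate (triethylsilyl group removed from 26; 4R,5S,6S,8S) | CC(C)(C)[Si]1(C(C)(C)C)OCC2=C3[C@@H](O1)C/C(C)=C/CC[C@@](C)(O)[C@@H](OS(C)(=O)=O)[C@H]3OC2=O | intermediate (not isolated)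
28 | (4R,5R,6S,8S)-8,13-O,O-(di-tert-butylsilanediyl)-4,5-epoxygermacra-1(10)E,7(11)-dien-12,6-olide | CC(C)(C)[Si]1(C(C)(C)C)OCC2=C3[C@@H](O1)C/C(C)=C/CC[C@@]4(C)O[C@@H]4[C@H]3OC2=O | intermediate (not isolated)
29 | (4R,5R,6S,8S)-4,5-epoxy-8,13-dihydroxygermacra-1(10)E,7(11)-dien-12,6-olide | OCC1=C2[C@@H](O)C/C(C)=C/CC[C@@]3(C)O[C@@H]3[C@H]2OC1=O | intermediate
30 | (4R,5R,6S,8S)-13-acetoxy-4,5-epoxy-8-hydroxygermacra-1(10)E,7(11)-dien-12,6-olide | CC(=O)OCC1=C2[C@@H](O)C/C(C)=C/CC[C@@]3(C)O[C@@H]3[C@H]2OC1=O | intermediate
31 | (2R)-3-chloro-2-hydroxy-2-methylpropanoic acid | OC(=O)[C@@](C)(O)CCl | starting material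
32 | trimethylsilyl (2R)-3-chloro-2-methyl-2-[(trimethylsilyl)oxy]propanoate | C[Si](C)(C)OC(=O)[C@@](C)(O[Si](C)(C)C)CCl | intermediate (not isolated)
33 | (2S)-3-chloro-2-methyl-2-[(trimethylsilyl)oxy]propanoyl chloride (same spatial arrangement as 31; the descriptor changes with the priorities) | ClC(=O)[C@@](C)(O[Si](C)(C)C)CCl | intermediate (not isolated)
34 | 2′-O-trimethylsilyl ether of 35 | CC(=O)OCC1=C2[C@@H](OC(=O)[C@@](C)(O[Si](C)(C)C)CCl)C/C(C)=C/CC[C@@]3(C)O[C@@H]3[C@H]2OC1=O | intermediate (not isolated)
35 | (4R,5R,6S,8S)-13-acetoxy-8-[(2R)-3-chloro-2-hydroxy-2-methylpropanoyloxy]-4,5-epoxygermacra-1(10)E,7(11)-dien-12,6-olide | CC(=O)OCC1=C2[C@@H](OC(=O)[C@@](C)(O)CCl)C/C(C)=C/CC[C@@]3(C)O[C@@H]3[C@H]2OC1=O | intermediate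
36 | (1R,4R,5R,6S,8S,10R)-13-acetoxy-8-[(2R)-3-chloro-2-hydroxy-2-methylpropanoyloxy]-1,10:4,5-diepoxygermacr-7(11)-en-12,6-olide (CNP0255009.1) | CC(=O)OCC1=C2[C@@H](OC(=O)[C@@](C)(O)CCl)C[C@@]3(C)O[C@@H]3CC[C@@]3(C)O[C@@H]3[C@H]2OC1=O | target

## Step count and risks

Total step count: 25. Longest linear sequence: 21 steps (steps 1–5 and 10–25, from (R)-linalool). The furan branch (steps 6–9) joins at step 10.

**Step 20 (key step, proposed new method).**
- Risk: intermolecular aldol oligomerisation may outrun closure of the strained ten-membered ring. The silyl dienol ether may be lost by protodesilylation at high dilution. Facial selection at C5 and C6 may be poor, since the Felkin preference at C4 and the tether-imposed furan face may not be compatible in one transition state.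
- Fallback (known chemistry only): sets out from 18 and returns at 25.
  - LiN(i-Pr)2 removes the only remaining ring proton (C6–H) of the 2-bromofuran, and iodine gives the 6-iodo-12-bromofuran silylene F1.
  - Acetonide methanolysis as in step 16 gives the diol F2, bis-silylation as in step 17 gives the bis(triethylsilyl) ether F3, and Swern oxidation as in step 18 gives the iodofuran aldehyde F4.
  - CrCl2 with catalytic NiCl2 in DMSO/THF at high dilution should insert into the C–I bond in preference to the C–Br bond. Addition of the furylchromium species to the C5 aldehyde is a Nozaki–Hiyama–Kishi macrocyclisation of a 2-halofuran, an established way to close medium carbocycles. It should give the furan-fused ten-membered carbinol F5, with C5 set by Felkin addition.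
  - Bromine–lithium exchange, borate trapping and peroxide oxidation as in step 15 (one extra equivalent of n-BuLi for the hydroxyl) give the 2-hydroxyfuran. This ketonises by protonation at C6 to 25, with C6 under thermodynamic control.

**Step 15.**
- Risk: protodeboronation of the electron-rich furyl borate before oxidation, or attack of basic peroxide on the butenolide or silylene. Either would give debrominated furan or ring-opened material.
- Fallback: sets out from 18 and returns at 20.
  - Bromine–lithium exchange and trapping with Me3SiCl gives the 12-trimethylsilylfuran F6.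
  - Singlet oxygen (O2, 5,10,15,20-tetraphenylporphyrin, light, −78 °C) adds across the furan. Silyl migration within the endoperoxide places the carbonyl on the former silyl carbon and gives the γ-hydroxybutenolide F7.
  - NaBH4 reduction of the lactol and acidification close the lactone to 20.

**Step 22.**
- Risk: fluoride may deprotonate C6 in competition with oxirane closure. That would lead to β-elimination of the mesylate to a γ-ylidene butenolide or to epimerisation at C6.
- Fallback: sets out from 25 and returns at 29, without mesylate or basic fluoride.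
  - Pyridinium p-toluenesulfonate in MeOH removes only the triethylsilyl group and gives the 4,5-diol F8.
  - Mitsunobu cyclodehydration (PPh3, diisopropyl azodicarboxylate) activates the secondary C5 hydroxyl as the oxyphosphonium ion. The tertiary C4 hydroxyl displaces it with inversion under neutral conditions to give 28.
  - HF·pyridine buffered with pyridine cleaves the silylene to 29.

**Step 25.**
- Risk: the 7(11)-ene ring with its C8 ester may expose the other face of C1=C10, giving the 1S,10S oxirane or a mixture.
- Fallback: sets out from 35 and returns at 36 by the two-step route that delivers the oxirane on the face opposite to direct electrophilic attack.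
  - N-bromosuccinimide in aqueous acetone forms the bromonium ion on the face that the peracid prefers. Water opens it at the tertiary C10 from the other side to give the (1S,10R)-1-bromo-10-hydroxy compound F9.
  - Ag2O in CH2Cl2 closes the oxirane by displacement of bromide at C1 with inversion, without the basic conditions that would attack the chlorohydrin ester.

## Further compounds

F1 | step 20 | 6-iodo derivative of 18 (2-bromo-5-iodofuran, O8/O13 silylene, acetonide; C8 S, C4 R) | CC(C)(C)[Si]1(C(C)(C)C)OCc2c(Br)oc(I)c2[C@H](C/C(C)=C/CC[C@@]3(C)OC(C)(C)OC3)O1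
F2 | step 20 | 4,5-diol of F1 | CC(C)(C)[Si]1(C(C)(C)C)OCc2c(Br)oc(I)c2[C@H](C/C(C)=C/CC[C@@](C)(O)CO)O1
F3 | step 20 | 4,5-bis(triethylsilyl) ether of F2 | CC(C)(C)[Si]1(C(C)(C)C)OCc2c(Br)oc(I)c2[C@H](C/C(C)=C/CC[C@@](C)(O[Si](CC)(CC)CC)CO[Si](CC)(CC)CC)O1
F4 | step 20 | 4-(triethylsilyloxy) C5 aldehyde of the 12-bromo-6-iodofuran (C4 R, C8 S) | CC(C)(C)[Si]1(C(C)(C)C)OCc2c(Br)oc(I)c2[C@H](C/C(C)=C/CC[C@@](C)(O[Si](CC)(CC)CC)C=O)O1
F5 | step 20 | furan-fused ten-membered carbinol (C5–C6 bond formed; 12-bromofuran; 4R,5S,8S) | CC(C)(C)[Si]1(C(C)(C)C)OCc2c(Br)oc3c2[C@@H](O1)C/C(C)=C/CC[C@@](C)(O[Si](CC)(CC)CC)[C@H]3O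
F6 | step 15 | 12-trimethylsilylfuran corresponding to 18 | CC(C)(C)[Si]1(C(C)(C)C)OCc2c([Si](C)(C)C)occ2[C@H](C/C(C)=C/CC[C@@]3(C)OC(C)(C)OC3)O1
F7 | step 15 | 6-hydroxy derivative of 20 (γ-hydroxybutenolide, both C6 epimers) | CC(C)(C)[Si]1(C(C)(C)C)OCC2=C(C(O)OC2=O)[C@H](C/C(C)=C/CC[C@@]3(C)OC(C)(C)OC3)O1
F8 | step 22 | (4R,5S,6S,8S)-8,13-O,O-(di-tert-butylsilanediyl)-4,5-dihydroxygermacra-1(10)E,7(11)-dien-12,6-olide | CC(C)(C)[Si]1(C(C)(C)C)OCC2=C3[C@@H](O1)C/C(C)=C/CC[C@@](C)(O)[C@@H](O)[C@H]3OC2=O
F9 | step 25 | (1S,10R)-1-bromo-10-hydroxy derivative of 35 | CC(=O)OCC1=C2[C@@H](OC(=O)[C@@](C)(O)CCl)C[C@@](C)(O)[C@@H](Br)CC[C@@]3(C)O[C@@H]3[C@H]2OC1=O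
A1 | alternative 1 | 8α,13-epidioxy-1β,10α:4α,5β-diepoxygermacr-7(11)-en-12,6α-olide | O1OCC2=C3[C@@H]1C[C@@]4(C)O[C@@H]4CC[C@@]4(C)O[C@@H]4[C@H]3OC2=O
A2 | alternative 1 | 1β,10α:4α,5β-diepoxygermacra-7,11(13)-dien-12,6α-olide | C=C2C3=CC[C@@]4(C)O[C@@H]4CC[C@@]4(C)O[C@@H]4[C@H]3OC2=O
A3 | alternative 2 | 13-acetoxy-8α-hydroxygermacra-1(10)E,4E,7(11)-trien-12,6α-olide | CC(=O)OCC1=C2[C@@H](O)C/C(C)=C/CC/C(C)=C/[C@H]2OC1=O
A4 | alternative 2 | 13-acetoxy-8α-hydroxygermacra-1(10)E,4E,7(11)-trien-12-oic acid (carboxyl cis to C6) | CC(=O)OC\C(C(=O)O)=C1/[C@@H](O)C/C(C)=C/CC/C(C)=C/C1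
A5 | alternative 2 | germacrone, (3E,7E)-3,7-dimethyl-10-(propan-2-ylidene)cyclodeca-3,7-dien-1-one | O=C1C/C(C)=C/CC/C(C)=C/CC1=C(C)C
A6 | alternative 3 | (3S,5E,9E)-3-(tert-butyldimethylsilyloxy)-5,9-dimethylcyclodeca-5,9-dien-1-one | C1[C@@H](O[Si](C)(C)C(C)(C)C)C/C(C)=C/CC/C(C)=C/C1=O
A7 | alternative 3 | (5S)-5-(tert-butyldimethylsilyloxy)-3-methylcyclohex-2-en-1-one | CC1=CC(=O)C[C@@H](O[Si](C)(C)C(C)(C)C)C1
A8 | alternative 3 | 1-methylcyclobutene | CC1=CCC1
A9 | alternative 3 | tricyclic [2+2] photoadduct of A7 and A8 (cyclobutane C5–C10–C1–C4; ring-fusion centres unassigned) | O=C1C[C@@H](O[Si](C)(C)C(C)(C)C)CC2(C)C1C1(C)CCC12
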